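**Assumption:** the target, 5,4'-dihydroxy-7,2'-dimethoxy-8-prenylflavone (C22H22O6), has no stereocentres and no E/Z-defined alkene, so it is achiral and no enantiocontrol is needed. Compounds 1 and 4 are taken as catalogue items. The route is designed from known reaction types and has not been run.

## Retrosynthetic overview
1. Target ⇐ removal of a MOM group from the 4'-O-MOM-protected 8-prenylflavone.
2. 8-Prenyl-5-hydroxy A-ring ⇐ Eu(III)-catalysed para-Claisen–Cope rearrangement of the flavone 5-O-prenyl ether, which fixes C8 regiochemistry and frees the 5-OH.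
3. 5-O-Prenyl ether ⇐ O-alkylation of the chelated 5-OH of a 5-hydroxy-7-methoxyflavone (4'-OH masked as MOM).
4. Flavone C-ring, the only ring formed (A and B rings are bought) ⇐ oxidative cyclisation of a 2',6'-dihydroxychalcone ⇐ Claisen–Schmidt condensation of 2',6'-dihydroxy-4'-methoxyacetophenone with 2-methoxy-4-(methoxymethoxy)benzaldehyde.

## Forward route

**Step 1**
Reactants: 1, 4-hydroxy-2-methoxybenzaldehyde; 2, chloromethyl methyl ether (MOMCl)
Product: 3, 2-methoxy-4-(methoxymethoxy)benzaldehyde
Conditions: MOMCl (1.5 eq), i-Pr2NEt (2 eq), CH2Cl2, 0 °C → rt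
Reagents that add atoms: MOMCl, COCCl
Why: O-alkylation of the only phenol gives a base-stable MOM acetal, so the 4-oxygen is not a free phenoxide that would deactivate the aldehyde in the aldol step and compete in the later prenylation.

**Step 2**
Reactants: 4, 1-(2,6-dihydroxy-4-methoxyphenyl)ethan-1-one (2',6'-dihydroxy-4'-methoxyacetophenone); 3, 2-methoxy-4-(methoxymethoxy)benzaldehyde
Product: 5, (E)-1-(2,6-dihydroxy-4-methoxyphenyl)-3-[2-methoxy-4-(methoxymethoxy)phenyl]prop-2-en-1-one (chalcone)
Conditions: 50% aq KOH (excess), EtOH, rt, 48–72 h; then AcOH to pH ~6 at 0 °C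
Reagents that add atoms: none
Why: Claisen–Schmidt aldol condensation with E1cB dehydration gives the thermodynamic E-enone; any chalcone that closes to the isomeric flavanone is carried forward, since both converge in Step 3.

**Step 3**
Reactants: 5, the chalcone
Product: 6, 5-hydroxy-7-methoxy-2-[2-methoxy-4-(methoxymethoxy)phenyl]-4H-chromen-4-one
Conditions: I2 (1.1 eq), pyridine, 95 °C; aq Na2S2O3 work-up
Reagents that add atoms: none
Why: Base-promoted 6-endo oxa-Michael closure to the flavanone, then iodine-mediated dehydrogenation (C3 iodination and loss of HI), gives the flavone. The two ortho OH groups are equivalent, so there is one regioisomer, and the pyridine buffer protects the MOM group from HI.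

**Step 4**
Reactants: 6, the 5-hydroxyflavone; 7, 1-bromo-3-methylbut-2-ene (prenyl bromide)
Product: 8, 7-methoxy-2-[2-methoxy-4-(methoxymethoxy)phenyl]-5-[(3-methylbut-2-en-1-yl)oxy]-4H-chromen-4-one
Conditions: prenyl bromide (2 eq), K2CO3 (3 eq), cat. TBAI, acetone, reflux
Reagents that add atoms: prenyl bromide, CC(C)=CCBr
Why: Williamson etherification (SN2) of the 5-OH, which is the only free hydroxyl; it is chelated to the carbonyl and so needs excess halide and heat.

**Step 5**
Reactants: 8, the 5-O-prenyl ether
Product: 9, 5-hydroxy-7-methoxy-2-[2-methoxy-4-(methoxymethoxy)phenyl]-8-(3-methylbut-2-en-1-yl)-4H-chromen-4-one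
Conditions: Eu(fod)3 (10 mol%), NaHCO3, PhCl, 85 °C
Reagents that add atoms: none
Why: Eu(III) chelation of the C4=O/5-O pair accelerates a [3,3] Claisen shift to C6, giving a 1,1-dimethylallyl dienone; a second [3,3] Cope shift moves the group to C8 as a normal prenyl, and tautomerisation restores the 5-OH (para-Claisen–Cope). The minor 6-(1,1-dimethylallyl) ortho product is removed by chromatography.

**Step 6**
Reactants: 9, the 4'-O-MOM 8-prenylflavone
Product: 10, 5-hydroxy-2-(4-hydroxy-2-methoxyphenyl)-7-methoxy-8-(3-methylbut-2-en-1-yl)-4H-chromen-4-one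
Conditions: 3 M aq HCl, MeOH, rt → 50 °C
Reagents that add atoms: none
Why: Acid-catalysed acetal hydrolysis removes the MOM group. The prenyl group sits between 7-OMe and the ring oxygen, so it has no neighbouring free OH to cyclise onto, and the aryl methyl ethers are inert.

## Compound list
1 | 4-hydroxy-2-methoxybenzaldehyde | COc1cc(O)ccc1C=O | starting material
2 | chloromethyl methyl ether (MOMCl) | COCCl | starting material (reagent)
3 | 2-methoxy-4-(methoxymethoxy)benzaldehyde | COCOc1ccc(C=O)c(OC)c1 | intermediate
4 | 1-(2,6-dihydroxy-4-methoxyphenyl)ethan-1-one | CC(=O)c1c(O)cc(OC)cc1O | starting material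
5 | (E)-1-(2,6-dihydroxy-4-methoxyphenyl)-3-[2-methoxy-4-(methoxymethoxy)phenyl]prop-2-en-1-one | COCOc1ccc(/C=C/C(=O)c2c(O)cc(OC)cc2O)c(OC)c1 | intermediate
6 | 5-hydroxy-7-methoxy-2-[2-methoxy-4-(methoxymethoxy)phenyl]-4H-chromen-4-one | COCOc1ccc(-c2cc(=O)c3c(O)cc(OC)cc3o2)c(OC)c1 | intermediate
7 | 1-bromo-3-methylbut-2-ene (prenyl bromide) | CC(C)=CCBr | starting material (reagent)
8 | 7-methoxy-2-[2-methoxy-4-(methoxymethoxy)phenyl]-5-[(3-methylbut-2-en-1-yl)oxy]-4H-chromen-4-one | COCOc1ccc(-c2cc(=O)c3c(OCC=C(C)C)cc(OC)cc3o2)c(OC)c1 | intermediate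
9 | 5-hydroxy-7-methoxy-2-[2-methoxy-4-(methoxymethoxy)phenyl]-8-(3-methylbut-2-en-1-yl)-4H-chromen-4-one | COCOc1ccc(-c2cc(=O)c3c(O)cc(OC)c(CC=C(C)C)c3o2)c(OC)c1 | intermediate
10 | 5-hydroxy-2-(4-hydroxy-2-methoxyphenyl)-7-methoxy-8-(3-methylbut-2-en-1-yl)-4H-chromen-4-one | COc1cc(O)ccc1-c1cc(=O)c2c(O)cc(OC)c(CC=C(C)C)c2o1 | target

## Summary
Total steps: 6. Longest linear sequence: 6 (1 → 3 → 5 → 6 → 8 → 9 → 10).

Three steps most likely to fail, each with a fallback that changes the approach:

1. **Step 5 (para-Claisen–Cope).** The rearrangement may stop at the ortho 6-(1,1-dimethylallyl) product or lose the prenyl group. Fallback: drop the sigmatropic route and install the prenyl by cross-coupling. Build the 5,7-dimethoxy analogue of 6 from 2'-hydroxy-4',6'-dimethoxyacetophenone, iodinate at C8 (NIS; 5-O-alkyl flavones iodinate at C8), couple with prenyl-Bpin (Suzuki–Miyaura), then use BCl3 for chelation-controlled 5-O-demethylation with MOM removal in the same step.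

2. **Step 2 (Claisen–Schmidt on the unprotected 2',6'-dihydroxyacetophenone).** The dianion is a sluggish enolate precursor and yields may be low. Fallback: avoid the chalcone. Acylate the LiHMDS polyanion of 4 with methyl 2-methoxy-4-(methoxymethoxy)benzoate to give the β-diketone, then cyclodehydrate with acid to the flavone (Baker–Venkataraman-type disconnection). If the MOM group is lost, re-protect the 4'-OH, which reacts selectively over the chelated 5-OH.

3. **Step 4 (alkylation of the chelated 5-OH).** Conversion may be slow, with some C-alkylation. Fallback: move the prenyl ether to the start. Mono-O-prenylate symmetric acetophenone 4 (the second OH stays chelated), then carry 2'-hydroxy-4'-methoxy-6'-prenyloxyacetophenone through the Claisen–Schmidt and I2/pyridine steps to reach 8 directly.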